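**Strategy.** The route rests on closing ring C (the pyranone) by forming the C4–C4a bond between the ketone carbon and ring A. Ring A is phloroglucinol-derived: in the open 3,5-dioxygenated aryl ether both carbons ortho to O1 are equivalent and activated by all three oxygens, so an intramolecular Friedel–Crafts acylation has only one outcome. The precursor is a quaternary aryl(aryloxymethyl)malonate in which C3 carries an extra allyl ester. This temporary group removes the C3–H (no ketene, no β-elimination of the aryloxide) and is later excised by Pd-catalysed decarboxylative asymmetric protonation, which sets the labile (3R) centre near the end. The tert-butyl ester is unmasked and cyclised in one operation.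

Key step: step 8

Assumption: 3,5-bis(allyloxy)phenol is made (step 6) rather than bought.
Assumption: the Pd/(S)-(CF3)3-t-BuPHOX/Meldrum's acid protonation in step 9 is taken to deliver the 3R ketone; the sense is checked in a pilot run and the (R)-ligand is used instead if it proves opposite.

**Step 1**
Reactants: 1 4-bromoresorcinol; 2 triisopropylsilyl chloride
Product: 3 2-bromo-5-(triisopropylsilyloxy)phenol
Conditions: TIPSCl (1.0 equiv), imidazole, DMF, −20 °C → 0 °C
Reagents that add atoms: triisopropylsilyl chloride, CC(C)[Si](Cl)(C(C)C)C(C)C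
Why: Selective phenol silylation, in which the bulky silyl chloride should react at the unhindered hydroxyl para to bromine rather than at the hydroxyl flanked by bromine (steric shielding, O–H···Br contact); regioisomer and bis-ether are removed by chromatography.

**Step 2**
Reactants: 3 2-bromo-5-(triisopropylsilyloxy)phenol; 4 3-chloro-3-methylbut-1-yne
Product: 7 8-bromo-2,2-dimethyl-5-(triisopropylsilyloxy)-2H-chromene, via aryl 1,1-dimethylpropargyl ether 5 (not isolated), via ortho-allenylphenol 6 (not isolated)
Conditions: 3-chloro-3-methylbut-1-yne, DBU, CuCl2 (cat.), MeCN, 0 °C; work-up, then crude ether in xylenes, 140 °C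
Reagents that add atoms: 3-chloro-3-methylbut-1-yne, CC(C)(Cl)C#C
Why: Copper-catalysed O-propargylation followed by an aromatic propargyl Claisen rearrangement that can only go to the single free ortho carbon (the other bears bromine), then 1,5-hydrogen shift and 6π oxa-electrocyclisation to the 2,2-dimethylchromene.

**Step 3**
Reactants: 7 8-bromo-2,2-dimethyl-5-(triisopropylsilyloxy)-2H-chromene; 8 (2-tert-butoxy-2-oxoethyl)zinc bromide
Product: 9 tert-butyl 2-[2,2-dimethyl-5-(triisopropylsilyloxy)-2H-chromen-8-yl]acetate
Conditions: BrZnCH2CO2t-Bu, Pd(dba)2 (cat.), Q-phos (cat.), THF, rt → 50 °C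
Reagents that add atoms: (2-tert-butoxy-2-oxoethyl)zinc bromide, CC(C)(C)OC(=O)C[Zn]Br
Why: Pd-catalysed Negishi-type α-arylation with a Reformatsky reagent, which runs under neutral conditions and tolerates electron-rich ortho-alkoxy aryl bromides, the silyl ether and the chromene alkene.

**Step 4**
Reactants: 9 tert-butyl 2-[2,2-dimethyl-5-(triisopropylsilyloxy)-2H-chromen-8-yl]acetate; 10 allyl chloroformate
Product: 11 1-allyl 3-tert-butyl 2-[2,2-dimethyl-5-(triisopropylsilyloxy)-2H-chromen-8-yl]malonate (racemic)
Conditions: LiHMDS (2.2 equiv), THF, −78 °C; ClCO2allyl, −78 → 0 °C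
Reagents that add atoms: allyl chloroformate, C=CCOC(Cl)=O
Why: Claisen-type C-acylation of the lithium ester enolate, in which the second equivalent of base deprotonates the more acidic malonate as it forms and so prevents proton exchange and double acylation.

**Step 5**
Reactants: 11 1-allyl 3-tert-butyl 2-[2,2-dimethyl-5-(triisopropylsilyloxy)-2H-chromen-8-yl]malonate; 12 formaldehyde
Product: 13 1-allyl 3-tert-butyl 2-[2,2-dimethyl-5-(triisopropylsilyloxy)-2H-chromen-8-yl]-2-(hydroxymethyl)malonate (racemic)
Conditions: aq. CH2O (37%), KHCO3 (cat.), THF, rt; neutral quench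
Reagents that add atoms: formaldehyde, C=O
Why: Base-catalysed aldol addition (hydroxymethylation) of the arylmalonate creates the quaternary C3 as a racemate, which is acceptable because C3 is re-set in step 9.

**Step 6**
Reactants: 14 phloroglucinol; 15 allyl bromide
Product: 16 3,5-bis(allyloxy)phenol
Conditions: allyl bromide (2.0 equiv), K2CO3, DMF, rt; chromatography
Reagents that add atoms: allyl bromide, C=CCBr
Why: Statistical Williamson etherification from which the bis-ether is separated; allyl is chosen because it is small, strongly activating for step 8 and removable by Pd(0) without base.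

**Step 7**
Reactants: 13 1-allyl 3-tert-butyl 2-[2,2-dimethyl-5-(triisopropylsilyloxy)-2H-chromen-8-yl]-2-(hydroxymethyl)malonate; 16 3,5-bis(allyloxy)phenol
Product: 17 1-allyl 3-tert-butyl 2-{[3,5-bis(allyloxy)phenoxy]methyl}-2-[2,2-dimethyl-5-(triisopropylsilyloxy)-2H-chromen-8-yl]malonate (racemic)
Conditions: PPh3, DIAD, toluene, 0 → 60 °C
Reagents that add atoms: 3,5-bis(allyloxy)phenol, Oc1cc(OCC=C)cc(OCC=C)c1
Why: Mitsunobu etherification of a primary alcohol with an acidic phenol; the quaternary neighbour has no hydrogen, so β-elimination and epimerisation cannot compete and only the slow neopentyl-type SN2 has to be driven by heating.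

**Step 8**
Reactants: 17 1-allyl 3-tert-butyl 2-{[3,5-bis(allyloxy)phenoxy]methyl}-2-[2,2-dimethyl-5-(triisopropylsilyloxy)-2H-chromen-8-yl]malonate
Product: 20 allyl 5,7-bis(allyloxy)-3-[2,2-dimethyl-5-(triisopropylsilyloxy)-2H-chromen-8-yl]-4-oxochromane-3-carboxylate (racemic), via malonic half-acid 18 (not isolated), via mixed trifluoroacetic anhydride 19 (not isolated)
Conditions: TFA, TFAA, CH2Cl2, 0 °C → rt (short)
Reagents that add atoms: none
Why: TFA cleaves the tert-butyl ester by E1 loss of isobutene to half-acid 18, TFAA converts it into mixed anhydride 19, and this acylium equivalent attacks the ring-A carbon ortho to the ether oxygen in an intramolecular Friedel–Crafts acylation, the closest known reaction type being the TFA/TFAA cyclisation of 3-aryloxypropanoic acids and their tert-butyl esters to chroman-4-ones. Ring C closes in a 6-exo-trig mode at the acyl carbon. No stereocentre is created: quaternary C3 is already present as a racemate and is left uncontrolled on purpose, since it is re-set under ligand control in step 9. Regioselectivity is secured by the substrate, because the two carbons ortho to the ether oxygen are homotopic and each is ortho or para to all three oxygens, the carbon between the two allyloxy groups cannot be reached by the three-atom tether, and attack from ring B would need a four-membered ring. Chemoselectivity rests on quaternary C3, which has no hydrogen, so ketene formation, enolisation and E1cB loss of the aryloxide are impossible, while the allyl ester, allyl ethers and TIPS ether tolerate TFA. The step needs short exposure at low temperature so that the acid-sensitive chromene double bond is not protonated.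

**Step 9**
Reactants: 20 allyl 5,7-bis(allyloxy)-3-[2,2-dimethyl-5-(triisopropylsilyloxy)-2H-chromen-8-yl]-4-oxochromane-3-carboxylate
Product: 22 (3R)-5,7-dihydroxy-3-[2,2-dimethyl-5-(triisopropylsilyloxy)-2H-chromen-8-yl]chroman-4-one, via (3R)-5,7-bis(allyloxy) isoflavanone 21 (not isolated)
Conditions: Pd2(dba)3 (cat.), (S)-(CF3)3-t-BuPHOX (cat.), Meldrum's acid (excess), 1,4-dioxane, rt; then Pd(PPh3)4 (cat.), 40 °C
Reagents that add atoms: none
Why: Pd(0) ionises the β-keto allyl ester, CO2 is lost and the chiral Pd-PHOX enolate is protonated by Meldrum's acid on one enantioface (decarboxylative asymmetric protonation), which should set C3 as R under ligand control; the slower Pd(0) cleavage of the two aryl allyl ethers with the same acidic allyl acceptor is then completed in the flask without base.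

**Step 10**
Reactants: 22 (3R)-5,7-dihydroxy-3-[2,2-dimethyl-5-(triisopropylsilyloxy)-2H-chromen-8-yl]chroman-4-one
Product: 23 (3R)-5,7-dihydroxy-3-(5-hydroxy-2,2-dimethyl-2H-chromen-8-yl)chroman-4-one
Conditions: HF·pyridine, pyridine, THF, 0 °C → rt
Reagents that add atoms: none
Why: Fluoride-mediated cleavage of the aryl silyl ether under mildly acidic conditions should leave the base-labile C3 centre and the chromene untouched.

**Compound list**
1 | 4-bromoresorcinol | Oc1ccc(Br)c(O)c1 | starting material
2 | triisopropylsilyl chloride | CC(C)[Si](Cl)(C(C)C)C(C)C | starting material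
3 | 2-bromo-5-(triisopropylsilyloxy)phenol | Oc1cc(O[Si](C(C)C)(C(C)C)C(C)C)ccc1Br | intermediate
4 | 3-chloro-3-methylbut-1-yne | CC(C)(Cl)C#C | starting material
5 | 1-bromo-2-(2-methylbut-3-yn-2-yloxy)-4-(triisopropylsilyloxy)benzene | C#CC(C)(C)Oc1cc(O[Si](C(C)C)(C(C)C)C(C)C)ccc1Br | intermediate
6 | 6-bromo-2-(3-methylbuta-1,2-dien-1-yl)-3-(triisopropylsilyloxy)phenol | CC(C)=C=Cc1c(O)c(Br)ccc1O[Si](C(C)C)(C(C)C)C(C)C | intermediate
7 | 8-bromo-2,2-dimethyl-5-(triisopropylsilyloxy)-2H-chromene | CC1(C)C=Cc2c(O[Si](C(C)C)(C(C)C)C(C)C)ccc(Br)c2O1 | intermediate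
8 | (2-tert-butoxy-2-oxoethyl)zinc bromide | CC(C)(C)OC(=O)C[Zn]Br | starting material
9 | tert-butyl 2-[2,2-dimethyl-5-(triisopropylsilyloxy)-2H-chromen-8-yl]acetate | CC1(C)C=Cc2c(O[Si](C(C)C)(C(C)C)C(C)C)ccc(CC(=O)OC(C)(C)C)c2O1 | intermediate
10 | allyl chloroformate | C=CCOC(Cl)=O | starting material
11 | 1-allyl 3-tert-butyl 2-[2,2-dimethyl-5-(triisopropylsilyloxy)-2H-chromen-8-yl]malonate (racemic) | CC1(C)C=Cc2c(O[Si](C(C)C)(C(C)C)C(C)C)ccc(C(C(=O)OCC=C)C(=O)OC(C)(C)C)c2O1 | intermediate
12 | formaldehyde (37% aqueous) | C=O | starting material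
13 | 1-allyl 3-tert-butyl 2-[2,2-dimethyl-5-(triisopropylsilyloxy)-2H-chromen-8-yl]-2-(hydroxymethyl)malonate (racemic) | CC1(C)C=Cc2c(O[Si](C(C)C)(C(C)C)C(C)C)ccc(C(CO)(C(=O)OCC=C)C(=O)OC(C)(C)C)c2O1 | intermediate
14 | phloroglucinol | Oc1cc(O)cc(O)c1 | starting material
15 | allyl bromide | C=CCBr | starting material
16 | 3,5-bis(allyloxy)phenol | Oc1cc(OCC=C)cc(OCC=C)c1 | intermediate
17 | 1-allyl 3-tert-butyl 2-{[3,5-bis(allyloxy)phenoxy]methyl}-2-[2,2-dimethyl-5-(triisopropylsilyloxy)-2H-chromen-8-yl]malonate (racemic) | CC1(C)C=Cc2c(O[Si](C(C)C)(C(C)C)C(C)C)ccc(C(COc3cc(OCC=C)cc(OCC=C)c3)(C(=O)OCC=C)C(=O)OC(C)(C)C)c2O1 | intermediate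
18 | 3-(allyloxy)-2-{[3,5-bis(allyloxy)phenoxy]methyl}-2-[2,2-dimethyl-5-(triisopropylsilyloxy)-2H-chromen-8-yl]-3-oxopropanoic acid (racemic half-acid) | CC1(C)C=Cc2c(O[Si](C(C)C)(C(C)C)C(C)C)ccc(C(COc3cc(OCC=C)cc(OCC=C)c3)(C(=O)OCC=C)C(=O)O)c2O1 | intermediate
19 | mixed anhydride of 18 with trifluoroacetic acid (racemic) | CC1(C)C=Cc2c(O[Si](C(C)C)(C(C)C)C(C)C)ccc(C(COc3cc(OCC=C)cc(OCC=C)c3)(C(=O)OCC=C)C(=O)OC(=O)C(F)(F)F)c2O1 | intermediate
20 | allyl 5,7-bis(allyloxy)-3-[2,2-dimethyl-5-(triisopropylsilyloxy)-2H-chromen-8-yl]-4-oxochromane-3-carboxylate (racemic) | CC1(C)C=Cc2c(O[Si](C(C)C)(C(C)C)C(C)C)ccc(C3(C(=O)OCC=C)COc4cc(OCC=C)cc(OCC=C)c4C3=O)c2O1 | intermediate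
21 | (3R)-5,7-bis(allyloxy)-3-[2,2-dimethyl-5-(triisopropylsilyloxy)-2H-chromen-8-yl]chroman-4-one | CC1(C)C=Cc2c(O[Si](C(C)C)(C(C)C)C(C)C)ccc([C@@H]3COc4cc(OCC=C)cc(OCC=C)c4C3=O)c2O1 | intermediate
22 | (3R)-5,7-dihydroxy-3-[2,2-dimethyl-5-(triisopropylsilyloxy)-2H-chromen-8-yl]chroman-4-one | CC1(C)C=Cc2c(O[Si](C(C)C)(C(C)C)C(C)C)ccc([C@@H]3COc4cc(O)cc(O)c4C3=O)c2O1 | intermediate
23 | (3R)-5,7-dihydroxy-3-(5-hydroxy-2,2-dimethyl-2H-chromen-8-yl)chroman-4-one | CC1(C)C=Cc2c(O)ccc([C@@H]3COc4cc(O)cc(O)c4C3=O)c2O1 | target

**Step count.** Total: 10 steps. Longest linear sequence: 9 steps (steps 1–5 and 7–10, from 4-bromoresorcinol); step 6 is a one-step side branch.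

**Steps most likely to fail**

Step 8. Acid-induced side reactions may occur during the in situ ester cleavage: protonation of the electron-rich chromene double bond (trifluoroacetate addition, dimerisation), capture of the tert-butyl cation by ring A, or decarboxylation of the half-acid before acylation. The fallback sets out from 17 and comes back at 20. It replaces the protic one-pot cascade by a stepwise aprotic sequence. The tert-butyl ester is cleaved with TMSOTf and 2,6-lutidine in CH2Cl2 at 0 °C, and aqueous work-up gives the isolated half-acid 18. Compound 18 is converted under neutral conditions with 1-chloro-N,N,2-trimethylprop-1-en-1-amine into the malonyl chloride half-ester F1. F1 is then closed by Lewis-acid Friedel–Crafts acylation (SnCl4, CH2Cl2, −78 °C) to 20, so the chromene never meets a strong protic acid or a free tert-butyl cation in the presence of an acylating species.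

Step 9. Enantioface discrimination in the protonation of the Pd enolate may be poor, because a 5-alkoxy group and a mono-ortho-substituted aryl group lie at the edge of the known scope; the sense of induction may be opposite, or C-allylation of the enolate may compete. The fallback sets out from 20 and comes back at 21. It separates decarboxylation from stereocontrol. Pd(PPh3)4 (cat.) and morpholine in THF at 0 °C cleave only the β-keto allyl ester, and the acid loses CO2 to give the racemic 5,7-bis(allyloxy) isoflavanone F2. Noyori asymmetric transfer hydrogenation under dynamic kinetic resolution (RuCl(p-cymene)(TsDPEN) of the antipode that gives the 3R series, HCO2H/Et3N, EtOAc, 40 °C) should reduce the rapidly racemising ketone to the cis-(3R,4R)-isoflavan-4-ol F3. Buffered Dess–Martin oxidation (NaHCO3, CH2Cl2, 0 °C) then returns ketone 21 with C3 intact, and 21 is deallylated as in the second stage of step 9.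

Step 7. SN2 displacement at the neopentyl-type carbon may be so slow that betaine decomposition or retro-aldol loss of formaldehyde from 13 overtakes ether formation. The fallback sets out from 13 and comes back at 17. It replaces the redox condensation by a pre-formed sulfonate and a free phenoxide. The alcohol is converted into the isolated neopentyl triflate F4 (Tf2O, 2,6-lutidine, CH2Cl2, −78 °C), which is displaced by the caesium phenoxide of 16 (Cs2CO3, DMF, rt) to give 17; no free alkoxide of 13 is formed at any point.

**Further compounds**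
F1 | step 8 | allyl 2-{[3,5-bis(allyloxy)phenoxy]methyl}-3-chloro-2-[2,2-dimethyl-5-(triisopropylsilyloxy)-2H-chromen-8-yl]-3-oxopropanoate (racemic acid chloride) | CC1(C)C=Cc2c(O[Si](C(C)C)(C(C)C)C(C)C)ccc(C(COc3cc(OCC=C)cc(OCC=C)c3)(C(=O)OCC=C)C(Cl)=O)c2O1
F2 | step 9 | racemic 5,7-bis(allyloxy)-3-[2,2-dimethyl-5-(triisopropylsilyloxy)-2H-chromen-8-yl]chroman-4-one | CC1(C)C=Cc2c(O[Si](C(C)C)(C(C)C)C(C)C)ccc(C3COc4cc(OCC=C)cc(OCC=C)c4C3=O)c2O1
F3 | step 9 | (3R,4R)-5,7-bis(allyloxy)-3-[2,2-dimethyl-5-(triisopropylsilyloxy)-2H-chromen-8-yl]chroman-4-ol (cis) | CC1(C)C=Cc2c(O[Si](C(C)C)(C(C)C)C(C)C)ccc([C@@H]3COc4cc(OCC=C)cc(OCC=C)c4[C@@H]3O)c2O1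
F4 | step 7 | 1-allyl 3-tert-butyl 2-[2,2-dimethyl-5-(triisopropylsilyloxy)-2H-chromen-8-yl]-2-{[(trifluoromethylsulfonyl)oxy]methyl}malonate (racemic) | CC1(C)C=Cc2c(O[Si](C(C)C)(C(C)C)C(C)C)ccc(C(COS(=O)(=O)C(F)(F)F)(C(=O)OCC=C)C(=O)OC(C)(C)C)c2O1
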